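**Strategy.** The ten-membered carbocycle (C1–C10, germacranolide numbering) is closed last, at C7–C8, on a preformed γ-lactone (O, C6, C7, C11, C12). The target's homoallylic array C13=C11–C7–C8–O is the retron of a carbonyl allylation: Cr(II) turns the 3-(bromomethyl)butenolide, whose β-carbon C7 is normally an electrophile, into an allylchromium nucleophile that attacks the tethered C8 aldehyde. This one operation closes the ring, creates C7 and C8 and shifts the double bond to unveil the α-methylene lactone. The precursor is an acyclic aldehyde with both ring-cis trisubstituted olefins in place, C14 masked as a dimethyl acetal and the single stereocentre C6 set by asymmetric vinylation.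

Key step: step 13

Numbering used throughout: C6 lactone O–CH, C7 ring-fusion CH, C8 CH–O-acyl, C9 CH2, C10(=C1) bearing C14, C2 and C3 CH2, C4(=C5) bearing C15, C11 lactone α-carbon, C12 lactone C=O, C13 exocyclic CH2.

Assumption: the chromium closure passes through the usual closed chair transition state and gives the 8α (8S) alcohol, so the isovalerate is installed with inversion; but-3-enylzinc bromide is used as its commercial THF solution.

Step 1
Reactants: 1 but-2-yne-1,4-diol
Product: 2 4-[(tert-butyldiphenylsilyl)oxy]but-2-yn-1-ol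
Conditions: NaH (1.0 equiv), THF, 0 °C; TBDPSCl (1.0 equiv), 0 °C → rt
Reagents that add atoms: tert-butyl(chloro)diphenylsilane CC(C)(C)[Si](Cl)(c1ccccc1)c1ccccc1
Why: Monosilylation of a symmetrical diol through its sparingly soluble monosodium alkoxide (Williamson-type O-silylation) differentiates the future C15–O from C6–O.

Step 2
Reactants: 2 4-[(tert-butyldiphenylsilyl)oxy]but-2-yn-1-ol
Product: 4 (2Z)-4-[(tert-butyldiphenylsilyl)oxy]-3-iodobut-2-en-1-ol, via cyclic sodium alkenylalanate 3 (not isolated)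
Conditions: Red-Al (1.5 equiv), THF, 0 °C; then I2, −78 → 0 °C; Rochelle salt work-up
Reagents that add atoms: iodine II
Why: Hydroxyl-directed trans-hydroalumination of the propargylic alcohol places aluminium on the distal alkyne carbon in a five-membered alanate, and iodinolysis with retention should give the (Z)-iodide in which iodine is cis to the CH2OH carbon (C6).

Step 3
Reactants: 4 (2Z)-4-[(tert-butyldiphenylsilyl)oxy]-3-iodobut-2-en-1-ol; 5 but-3-en-1-ylzinc bromide
Product: 6 (2E)-3-{[(tert-butyldiphenylsilyl)oxy]methyl}hepta-2,6-dien-1-ol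
Conditions: Pd(dppf)Cl2 (5 mol%), 5 (2.5 equiv), THF, rt → 45 °C
Reagents that add atoms: none
Why: Negishi sp2–sp3 cross-coupling proceeds with retention at the alkenyl iodide, so C3 ends cis to C6 and the ring-cis C4=C5 olefin is fixed.

Step 4
Reactants: 7 4-[(tert-butyldimethylsilyl)oxy]butanal
Product: 8 4-[(tert-butyldimethylsilyl)oxy]-2-methylidenebutanal
Conditions: 37% aq. HCHO, pyrrolidine (10 mol%), propionic acid (10 mol%), i-PrOH, 45 °C
Reagents that add atoms: formaldehyde C=O
Why: Amine-catalysed Mannich condensation–elimination (organocatalytic α-methylenation of an aldehyde) should give the 2-substituted acrolein that carries C14, C10, C9 and C8.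

Step 5
Reactants: 6 (2E)-3-{[(tert-butyldiphenylsilyl)oxy]methyl}hepta-2,6-dien-1-ol; 8 4-[(tert-butyldimethylsilyl)oxy]-2-methylidenebutanal
Product: 9 (2E,6E)-2-{2-[(tert-butyldimethylsilyl)oxy]ethyl}-6-{[(tert-butyldiphenylsilyl)oxy]methyl}-8-hydroxyocta-2,6-dienal
Conditions: Hoveyda–Grubbs II (5 mol%), 8 (3 equiv), CH2Cl2, 40 °C
Reagents that add atoms: none
Why: Olefin cross-metathesis of a terminal alkene with a 2-substituted acrolein should give the trisubstituted enal under thermodynamic control with C2 trans to the formyl group, which is the ring-cis C1=C10 geometry, while the trisubstituted C4=C5 olefin stays inert.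

Step 6
Reactants: 9 (2E,6E)-2-{2-[(tert-butyldimethylsilyl)oxy]ethyl}-6-{[(tert-butyldiphenylsilyl)oxy]methyl}-8-hydroxyocta-2,6-dienal
Product: 10 (2E,6E)-9-[(tert-butyldimethylsilyl)oxy]-3-{[(tert-butyldiphenylsilyl)oxy]methyl}-7-(dimethoxymethyl)nona-2,6-dien-1-ol
Conditions: HC(OMe)3, PPTS (5 mol%), MeOH, 0 °C
Reagents that add atoms: trimethyl orthoformate COC(OC)OC
Why: Acid-catalysed acetalisation with orthoformate as water scavenger masks the C14 enal, and PPTS at 0 °C should spare both silyl ethers.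

Step 7
Reactants: 10 (2E,6E)-9-[(tert-butyldimethylsilyl)oxy]-3-{[(tert-butyldiphenylsilyl)oxy]methyl}-7-(dimethoxymethyl)nona-2,6-dien-1-ol
Product: 11 (2E,6E)-9-[(tert-butyldimethylsilyl)oxy]-3-{[(tert-butyldiphenylsilyl)oxy]methyl}-7-(dimethoxymethyl)nona-2,6-dienal
Conditions: activated MnO2, CH2Cl2, rt
Reagents that add atoms: none
Why: Manganese dioxide oxidises only the allylic alcohol and, being neutral, should keep the neral-type geometry of the C4=C5 olefin.

Step 8
Reactants: 11 (2E,6E)-9-[(tert-butyldimethylsilyl)oxy]-3-{[(tert-butyldiphenylsilyl)oxy]methyl}-7-(dimethoxymethyl)nona-2,6-dienal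
Product: 12 (3S,4E,8E)-11-[(tert-butyldimethylsilyl)oxy]-5-{[(tert-butyldiphenylsilyl)oxy]methyl}-9-(dimethoxymethyl)undeca-1,4,8-trien-3-ol
Conditions: divinylzinc made in the flask (vinylmagnesium bromide 2.4 equiv, ZnCl2 1.2 equiv, Et2O, then 1,4-dioxane to precipitate magnesium salts); (2S)-(−)-3-exo-(morpholino)isoborneol (10 mol%), toluene, −20 °C
Reagents that add atoms: vinylmagnesium bromide C=C[Mg]Br
Why: Amino-alcohol-catalysed asymmetric addition of a vinylzinc reagent to an aldehyde should deliver the vinyl group to the Si face, as this ligand does with simple aldehydes, setting C6 as the 3S carbinol by catalyst control.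

Step 9
Reactants: 12 (3S,4E,8E)-11-[(tert-butyldimethylsilyl)oxy]-5-{[(tert-butyldiphenylsilyl)oxy]methyl}-9-(dimethoxymethyl)undeca-1,4,8-trien-3-ol; 13 2-(bromomethyl)prop-2-enoic acid
Product: 14 (3S,4E,8E)-11-[(tert-butyldimethylsilyl)oxy]-5-{[(tert-butyldiphenylsilyl)oxy]methyl}-9-(dimethoxymethyl)undeca-1,4,8-trien-3-yl 2-(bromomethyl)prop-2-enoate
Conditions: DCC, DMAP (5 mol%), CH2Cl2, −20 → 0 °C
Reagents that add atoms: none
Why: Steglich esterification acylates the only free hydroxyl with retention at C6, and low temperature with little DMAP limits SN2′ attack on the allylic bromide.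

Step 10
Reactants: 14 (3S,4E,8E)-11-[(tert-butyldimethylsilyl)oxy]-5-{[(tert-butyldiphenylsilyl)oxy]methyl}-9-(dimethoxymethyl)undeca-1,4,8-trien-3-yl 2-(bromomethyl)prop-2-enoate
Product: 15 (5R)-3-(bromomethyl)-5-[(1E,5E)-8-[(tert-butyldimethylsilyl)oxy]-2-{[(tert-butyldiphenylsilyl)oxy]methyl}-6-(dimethoxymethyl)octa-1,5-dien-1-yl]furan-2(5H)-one
Conditions: Grubbs II (10 mol%), CH2Cl2 (5 mM), 40 °C
Reagents that add atoms: none
Why: Ring-closing metathesis between the monosubstituted C7 vinyl group and the acrylate closes the five-membered butenolide faster than any reaction at the two hindered trisubstituted olefins, and C6 is untouched.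

Step 11
Reactants: 15 (5R)-3-(bromomethyl)-5-[(1E,5E)-8-[(tert-butyldimethylsilyl)oxy]-2-{[(tert-butyldiphenylsilyl)oxy]methyl}-6-(dimethoxymethyl)octa-1,5-dien-1-yl]furan-2(5H)-one
Product: 16 (5R)-3-(bromomethyl)-5-[(1E,5E)-2-{[(tert-butyldiphenylsilyl)oxy]methyl}-6-(dimethoxymethyl)-8-hydroxyocta-1,5-dien-1-yl]furan-2(5H)-one
Conditions: CSA (10 mol%), MeOH/CH2Cl2 (1:1), 0 °C
Reagents that add atoms: none
Why: Acid-catalysed methanolysis removes the primary alkyl TBS ether far faster than the TBDPS ether, and in methanol the dimethyl acetal only exchanges with itself.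

Step 12
Reactants: 16 (5R)-3-(bromomethyl)-5-[(1E,5E)-2-{[(tert-butyldiphenylsilyl)oxy]methyl}-6-(dimethoxymethyl)-8-hydroxyocta-1,5-dien-1-yl]furan-2(5H)-one
Product: 17 (3E,7E)-8-[(2R)-4-(bromomethyl)-5-oxo-2,5-dihydrofuran-2-yl]-7-{[(tert-butyldiphenylsilyl)oxy]methyl}-3-(dimethoxymethyl)octa-3,7-dienal
Conditions: Dess–Martin periodinane, NaHCO3, CH2Cl2, 0 °C; crude aldehyde used at once
Reagents that add atoms: none
Why: Buffered Dess–Martin oxidation gives the β,γ-unsaturated aldehyde under non-basic conditions that should not move the C1=C10 olefin into conjugation or touch the acidic C6–H.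

Step 13
Reactants: 17 (3E,7E)-8-[(2R)-4-(bromomethyl)-5-oxo-2,5-dihydrofuran-2-yl]-7-{[(tert-butyldiphenylsilyl)oxy]methyl}-3-(dimethoxymethyl)octa-3,7-dienal
Product: 19 (3aR,4S,6E,10E,11aR)-10-{[(tert-butyldiphenylsilyl)oxy]methyl}-6-(dimethoxymethyl)-4-hydroxy-3-methylidene-3a,4,5,8,9,11a-hexahydrocyclodeca[b]furan-2(3H)-one, via allylchromium(III) dichloride 18 (not isolated)
Conditions: CrCl2 (10 equiv), degassed THF/DMF (4:1), rt; 17 added by syringe pump over 12 h to a final 2 mM
Reagents that add atoms: none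
Why: Two equivalents of Cr(II) reduce the allylic C13–Br bond of 17 to the allylchromium(III) species 18, which adds through its γ-carbon C7 (formerly the electrophilic β-carbon of the butenolide) to the tethered aldehyde carbon C8 in an intramolecular Nozaki–Hiyama–Kishi allylation, the ring-closing counterpart of the known chromium-mediated allylation of aldehydes with 3-(bromomethyl)furan-2(5H)-ones and 2-(bromomethyl)acrylates. The ten-membered ring closes in a 10-exo-trig carbonyl addition (SE2′ at the allyl unit), which moves the double bond to C11=C13 and so reveals the α-methylene lactone. C7 is controlled by the C6 stereocentre: allylic 1,3-strain across the C4=C5 olefin (C3 is cis to C6) holds H6 in the olefin plane, so the tether returns over the H6 face and C8 bonds anti to C5, giving the trans-fused lactone. C8 follows from a chair Zimmerman–Traxler transition state in which the ring-locked E-type γ-substituent (C6) and the aldehyde substituent (C9) are both equatorial, giving the 7,8-anti (8S, 8α) alcohol that step 14 inverts. The step needs metalation of the allylic bromide only, γ- and not α-attack (α-attack would give a twelve-membered ring) and ring closure in preference to oligomerisation; these rest on the high reactivity of the bromomethyl-butenolide toward Cr(II), the SE2′ preference of allylchromium reagents, and slow addition at high dilution aided by the two ring-cis olefins that fold the chain.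

Step 14
Reactants: 19 (3aR,4S,6E,10E,11aR)-10-{[(tert-butyldiphenylsilyl)oxy]methyl}-6-(dimethoxymethyl)-4-hydroxy-3-methylidene-3a,4,5,8,9,11a-hexahydrocyclodeca[b]furan-2(3H)-one; 20 3-methylbutanoic acid
Product: 21 (3aR,4R,6E,10E,11aR)-10-{[(tert-butyldiphenylsilyl)oxy]methyl}-6-(dimethoxymethyl)-3-methylidene-2-oxo-2,3,3a,4,5,8,9,11a-octahydrocyclodeca[b]furan-4-yl 3-methylbutanoate
Conditions: PPh3, DIAD, 20 (3 equiv each; betaine preformed), toluene, 0 °C → rt
Reagents that add atoms: none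
Why: Mitsunobu esterification displaces the activated C8 oxygen by isovalerate in an SN2 step, inverting 8S to the required 8R (8β) ester in the same operation that installs the acyl group.

Step 15
Reactants: 21 (3aR,4R,6E,10E,11aR)-10-{[(tert-butyldiphenylsilyl)oxy]methyl}-6-(dimethoxymethyl)-3-methylidene-2-oxo-2,3,3a,4,5,8,9,11a-octahydrocyclodeca[b]furan-4-yl 3-methylbutanoate
Product: 23 CNP0345200.3 (target), via 15-hydroxy dimethyl acetal 22 (not isolated)
Conditions: HF·pyridine, pyridine, THF, 0 °C → rt; then H2O, PPTS (cat.), rt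
Reagents that add atoms: water O
Why: Fluoride cleaves the primary TBDPS ether and the mildly acidic aqueous medium then hydrolyses the conjugated dimethyl acetal to the C14 enal, conditions under which the ester, the lactone and the stereocentres should be stable.

**Compound list**

1 | but-2-yne-1,4-diol | OCC#CCO | starting material
2 | 4-[(tert-butyldiphenylsilyl)oxy]but-2-yn-1-ol | OCC#CCO[Si](c1ccccc1)(c1ccccc1)C(C)(C)C | intermediate
3 | sodium 3-{[(tert-butyldiphenylsilyl)oxy]methyl}-2,2-bis(2-methoxyethoxy)-2,5-dihydro-1,2-oxaluminol-2-uide (cyclic alkenylalanate) | [Na+].COCCO[Al-]1(OCCOC)OC/C=C1/CO[Si](c2ccccc2)(c2ccccc2)C(C)(C)C | intermediate (not isolated)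
4 | (2Z)-4-[(tert-butyldiphenylsilyl)oxy]-3-iodobut-2-en-1-ol | OC/C=C(\I)CO[Si](c1ccccc1)(c1ccccc1)C(C)(C)C | intermediate
5 | but-3-en-1-ylzinc bromide | C=CCC[Zn]Br | starting material
6 | (2E)-3-{[(tert-butyldiphenylsilyl)oxy]methyl}hepta-2,6-dien-1-ol | OC/C=C(/CO[Si](c1ccccc1)(c1ccccc1)C(C)(C)C)CCC=C | intermediate
7 | 4-[(tert-butyldimethylsilyl)oxy]butanal | O=CCCCO[Si](C)(C)C(C)(C)C | starting material
8 | 4-[(tert-butyldimethylsilyl)oxy]-2-methylidenebutanal | C=C(C=O)CCO[Si](C)(C)C(C)(C)C | intermediate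
9 | (2E,6E)-2-{2-[(tert-butyldimethylsilyl)oxy]ethyl}-6-{[(tert-butyldiphenylsilyl)oxy]methyl}-8-hydroxyocta-2,6-dienal | OC/C=C(/CO[Si](c1ccccc1)(c1ccccc1)C(C)(C)C)CC/C=C(/C=O)CCO[Si](C)(C)C(C)(C)C | intermediate
10 | (2E,6E)-9-[(tert-butyldimethylsilyl)oxy]-3-{[(tert-butyldiphenylsilyl)oxy]methyl}-7-(dimethoxymethyl)nona-2,6-dien-1-ol | OC/C=C(/CO[Si](c1ccccc1)(c1ccccc1)C(C)(C)C)CC/C=C(/C(OC)OC)CCO[Si](C)(C)C(C)(C)C | intermediate
11 | (2E,6E)-9-[(tert-butyldimethylsilyl)oxy]-3-{[(tert-butyldiphenylsilyl)oxy]methyl}-7-(dimethoxymethyl)nona-2,6-dienal | O=C/C=C(/CO[Si](c1ccccc1)(c1ccccc1)C(C)(C)C)CC/C=C(/C(OC)OC)CCO[Si](C)(C)C(C)(C)C | intermediate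
12 | (3S,4E,8E)-11-[(tert-butyldimethylsilyl)oxy]-5-{[(tert-butyldiphenylsilyl)oxy]methyl}-9-(dimethoxymethyl)undeca-1,4,8-trien-3-ol | C=C[C@H](O)/C=C(/CO[Si](c1ccccc1)(c1ccccc1)C(C)(C)C)CC/C=C(/C(OC)OC)CCO[Si](C)(C)C(C)(C)C | intermediate
13 | 2-(bromomethyl)prop-2-enoic acid | C=C(CBr)C(=O)O | starting material
14 | (3S,4E,8E)-11-[(tert-butyldimethylsilyl)oxy]-5-{[(tert-butyldiphenylsilyl)oxy]methyl}-9-(dimethoxymethyl)undeca-1,4,8-trien-3-yl 2-(bromomethyl)prop-2-enoate | C=C[C@H](OC(=O)C(=C)CBr)/C=C(/CO[Si](c1ccccc1)(c1ccccc1)C(C)(C)C)CC/C=C(/C(OC)OC)CCO[Si](C)(C)C(C)(C)C | intermediate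
15 | (5R)-3-(bromomethyl)-5-[(1E,5E)-8-[(tert-butyldimethylsilyl)oxy]-2-{[(tert-butyldiphenylsilyl)oxy]methyl}-6-(dimethoxymethyl)octa-1,5-dien-1-yl]furan-2(5H)-one | O=C1O[C@H](/C=C(/CO[Si](c2ccccc2)(c2ccccc2)C(C)(C)C)CC/C=C(/C(OC)OC)CCO[Si](C)(C)C(C)(C)C)C=C1CBr | intermediate
16 | (5R)-3-(bromomethyl)-5-[(1E,5E)-2-{[(tert-butyldiphenylsilyl)oxy]methyl}-6-(dimethoxymethyl)-8-hydroxyocta-1,5-dien-1-yl]furan-2(5H)-one | O=C1O[C@H](/C=C(/CO[Si](c2ccccc2)(c2ccccc2)C(C)(C)C)CC/C=C(/C(OC)OC)CCO)C=C1CBr | intermediate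
17 | (3E,7E)-8-[(2R)-4-(bromomethyl)-5-oxo-2,5-dihydrofuran-2-yl]-7-{[(tert-butyldiphenylsilyl)oxy]methyl}-3-(dimethoxymethyl)octa-3,7-dienal | O=C1O[C@H](/C=C(/CO[Si](c2ccccc2)(c2ccccc2)C(C)(C)C)CC/C=C(/C(OC)OC)CC=O)C=C1CBr | intermediate
18 | allylchromium(III) dichloride derived from 17 (CrCl2 on C13 in place of Br) | O=C1O[C@H](/C=C(/CO[Si](c2ccccc2)(c2ccccc2)C(C)(C)C)CC/C=C(/C(OC)OC)CC=O)C=C1C[Cr](Cl)Cl | intermediate (not isolated)
19 | (3aR,4S,6E,10E,11aR)-10-{[(tert-butyldiphenylsilyl)oxy]methyl}-6-(dimethoxymethyl)-4-hydroxy-3-methylidene-3a,4,5,8,9,11a-hexahydrocyclodeca[b]furan-2(3H)-one (8α-hydroxy, trans-fused 6α,12-olide) | C=C1C(=O)O[C@@H]2/C=C(/CO[Si](c3ccccc3)(c3ccccc3)C(C)(C)C)CC/C=C(/C(OC)OC)C[C@H](O)[C@@H]12 | intermediate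
20 | 3-methylbutanoic acid (isovaleric acid) | CC(C)CC(=O)O | starting material
21 | (3aR,4R,6E,10E,11aR)-10-{[(tert-butyldiphenylsilyl)oxy]methyl}-6-(dimethoxymethyl)-3-methylidene-2-oxo-2,3,3a,4,5,8,9,11a-octahydrocyclodeca[b]furan-4-yl 3-methylbutanoate | C=C1C(=O)O[C@@H]2/C=C(/CO[Si](c3ccccc3)(c3ccccc3)C(C)(C)C)CC/C=C(/C(OC)OC)C[C@@H](OC(=O)CC(C)C)[C@@H]12 | intermediate
22 | (3aR,4R,6E,10E,11aR)-6-(dimethoxymethyl)-10-(hydroxymethyl)-3-methylidene-2-oxo-2,3,3a,4,5,8,9,11a-octahydrocyclodeca[b]furan-4-yl 3-methylbutanoate | C=C1C(=O)O[C@@H]2/C=C(/CO)CC/C=C(/C(OC)OC)C[C@@H](OC(=O)CC(C)C)[C@@H]12 | intermediate (not isolated)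
23 | CNP0345200.3, (3aR,4R,6E,10E,11aR)-6-formyl-10-(hydroxymethyl)-3-methylidene-2-oxo-2,3,3a,4,5,8,9,11a-octahydrocyclodeca[b]furan-4-yl 3-methylbutanoate | C=C1C(=O)O[C@@H]2/C=C(/CO)CC/C=C(/C=O)C[C@@H](OC(=O)CC(C)C)[C@@H]12 | target

**Step count and risks**

Total step count: 15. Longest linear sequence: 14 (steps 1–3 and 5–15, from but-2-yne-1,4-diol); step 4 is a one-step branch.

Steps most likely to fail:

1. Step 13 (ring closure). The allylchromium species may be lost to intermolecular allylation (oligomers) or to a 1,4-elimination that opens the butenolide. The β,γ-unsaturated aldehyde may drift into conjugation during the slow addition. Bond formation on the other face of C7 would give the cis-fused lactone. Fallback, setting out from 16 and coming back at 19: the allyl nucleophile is prepared as a stable reagent before the aldehyde exists. Pd-catalysed borylation of the allylic bromide of 16 (bis(pinacolato)diboron, Pd2(dba)3, toluene, 50 °C) should give the allylboronate alcohol F1. Dess–Martin oxidation then gives the allylboronate aldehyde F2. Heating F2 in toluene at 2 mM should effect an intramolecular allylboration through the same chair transition state, with no reductant and no Lewis-acidic metal salt present, and work-up with aqueous triethanolamine releases 19.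

2. Step 14 (Mitsunobu inversion). Displacement at the hindered ring carbinol may stall at the alkoxyphosphonium stage, or E2 elimination toward the allylic C9 may give a conjugated diene. Fallback, setting out from 19 and coming back at 21: activation and displacement are separated. Chloromethanesulfonyl chloride and pyridine convert 19 into the chloromethanesulfonate F3, which is displaced with inversion by caesium 3-methylbutanoate and 18-crown-6 in toluene at 60 °C to give 21.

3. Step 10 (butenolide metathesis). The ruthenium alkylidene formed at the C7 vinyl group may close onto the C1=C10 olefin to give a seven-membered carbocycle, or the electron-poor 2-(bromomethyl)acrylate may fail to engage. Fallback, setting out from 11 and coming back at 15, without metathesis: Zn–ProPhenol/Me2Zn alkynylation of 11 with methyl propiolate (ligand antipode chosen for the R carbinol) gives the γ-hydroxy ynoate F4. Lindlar semihydrogenation gives the (Z)-enoate, which lactonises to the α-unsubstituted butenolide F5. Morita–Baylis–Hillman hydroxymethylation (aqueous formaldehyde, imidazole) gives the 3-(hydroxymethyl)butenolide F6. Appel bromination (CBr4, PPh3) then gives 15.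

**Further compounds**

F1 | step 13 | (5R)-5-[(1E,5E)-2-{[(tert-butyldiphenylsilyl)oxy]methyl}-6-(dimethoxymethyl)-8-hydroxyocta-1,5-dien-1-yl]-3-[(4,4,5,5-tetramethyl-1,3,2-dioxaborolan-2-yl)methyl]furan-2(5H)-one | O=C1O[C@H](/C=C(/CO[Si](c2ccccc2)(c2ccccc2)C(C)(C)C)CC/C=C(/C(OC)OC)CCO)C=C1CB1OC(C)(C)C(C)(C)O1
F2 | step 13 | (3E,7E)-7-{[(tert-butyldiphenylsilyl)oxy]methyl}-3-(dimethoxymethyl)-8-{(2R)-5-oxo-4-[(4,4,5,5-tetramethyl-1,3,2-dioxaborolan-2-yl)methyl]-2,5-dihydrofuran-2-yl}octa-3,7-dienal | O=C1O[C@H](/C=C(/CO[Si](c2ccccc2)(c2ccccc2)C(C)(C)C)CC/C=C(/C(OC)OC)CC=O)C=C1CB1OC(C)(C)C(C)(C)O1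
F3 | step 14 | (3aS,4S,6E,10E,11aR)-10-{[(tert-butyldiphenylsilyl)oxy]methyl}-6-(dimethoxymethyl)-3-methylidene-2-oxo-2,3,3a,4,5,8,9,11a-octahydrocyclodeca[b]furan-4-yl chloromethanesulfonate | C=C1C(=O)O[C@@H]2/C=C(/CO[Si](c3ccccc3)(c3ccccc3)C(C)(C)C)CC/C=C(/C(OC)OC)C[C@H](OS(=O)(=O)CCl)[C@@H]12
F4 | step 10 | methyl (4R,5E,9E)-12-[(tert-butyldimethylsilyl)oxy]-6-{[(tert-butyldiphenylsilyl)oxy]methyl}-10-(dimethoxymethyl)-4-hydroxydodeca-5,9-dien-2-ynoate | COC(=O)C#C[C@H](O)/C=C(/CO[Si](c1ccccc1)(c1ccccc1)C(C)(C)C)CC/C=C(/C(OC)OC)CCO[Si](C)(C)C(C)(C)C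
F5 | step 10 | (5S)-5-[(1E,5E)-8-[(tert-butyldimethylsilyl)oxy]-2-{[(tert-butyldiphenylsilyl)oxy]methyl}-6-(dimethoxymethyl)octa-1,5-dien-1-yl]furan-2(5H)-one | O=C1O[C@H](/C=C(/CO[Si](c2ccccc2)(c2ccccc2)C(C)(C)C)CC/C=C(/C(OC)OC)CCO[Si](C)(C)C(C)(C)C)C=C1
F6 | step 10 | (5R)-5-[(1E,5E)-8-[(tert-butyldimethylsilyl)oxy]-2-{[(tert-butyldiphenylsilyl)oxy]methyl}-6-(dimethoxymethyl)octa-1,5-dien-1-yl]-3-(hydroxymethyl)furan-2(5H)-one | O=C1O[C@H](/C=C(/CO[Si](c2ccccc2)(c2ccccc2)C(C)(C)C)CC/C=C(/C(OC)OC)CCO[Si](C)(C)C(C)(C)C)C=C1CO
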